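**Retrosynthetic overview**
1. Acid ⇐ methyl ester. The side chain is cut at the C8'–C9' sp3–sp2 bond, giving an ω‑vinyl dioxolane ester and a C8 trienyl iodide (B‑alkyl Suzuki coupling, last C–C bond).
2. Key disconnection: the C3–O bond of the dioxolane. The precursor is a tertiary hydroperoxide tethered to an (E)‑β‑methyl enoate, closed by a new catalytic enantioselective 5‑exo peroxa‑Michael addition. This step sets C3 and sorts C5.
3. Second C–O disconnection: C5–OOH ⇐ 1,1‑disubstituted alkene (HBr, then silver‑assisted perhydrolysis). C5 enters racemic.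
4. Skipped dienoate ⇐ 2‑substituted allyl chloride + (Z)‑β‑boryl crotonate. Allyl chloride ⇐ heptenyl Grignard + methallyl dichloride.
5. There is only one ring, the 1,2‑dioxolane, and it is formed in step 5.

Numbering: dioxolane O1–O2–C3–C4–C5; side‑chain carbons carry primes. The target is (3S,5R), with the two methyl groups trans.

The squaramide pseudo‑enantiomer (quinine‑ or quinidine‑derived) is chosen to give the (3S) configuration.

**Step 1**
Reactants: 1 7-bromohept-1-ene; 2 3-chloro-2-(chloromethyl)prop-1-ene
Product: 4 2-(chloromethyl)deca-1,9-diene, via hept-6-en-1-ylmagnesium bromide 3 (not isolated)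
Conditions: Mg, THF, rt; then added to 2 (3 equiv), Li2CuCl4 (3 mol%), THF, −20 to 0 °C
Reagents that add atoms: none
Why: Copper‑catalysed allylic substitution of a Grignard reagent (Kochi‑type coupling); the two allylic termini of 2 are equivalent, so direct and allyl‑shifted attack give the same product, the excess of cheap 2 suppresses double alkylation, and no stereocentre is formed.

**Step 2**
Reactants: 5 methyl but-2-ynoate
Product: 6 methyl (2Z)-3-(4,4,5,5-tetramethyl-1,3,2-dioxaborolan-2-yl)but-2-enoate
Conditions: B2pin2 (1.1 equiv), CuCl (3 mol%), Xantphos (3 mol%), NaOtBu (6 mol%), MeOH (2 equiv), THF, rt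
Reagents that add atoms: bis(pinacolato)diboron, CC1(C)OB(OC1(C)C)B1OC(C)(C)C(C)(C)O1
Why: Copper‑catalysed syn borylcupration/protonation of an ynoate puts boron on the β‑carbon cis to the new H, which fixes the alkene geometry (CH3 cis to CO2Me).

**Step 3**
Reactants: 4 2-(chloromethyl)deca-1,9-diene; 6 methyl (2Z)-3-(4,4,5,5-tetramethyl-1,3,2-dioxaborolan-2-yl)but-2-enoate
Product: 7 methyl (2E)-3-methyl-5-methylidenetrideca-2,12-dienoate
Conditions: Pd(dppf)Cl2 (3 mol%), K3PO4 (2 equiv), THF/H2O 10:1, 45 °C
Reagents that add atoms: none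
Why: Suzuki–Miyaura allyl–alkenyl coupling; the symmetrical 2‑substituted π‑allyl palladium from 4 leaves no regiochemical choice and the alkenyl boronate transfers with retention, giving the (2E) skipped dienoate.

**Step 4**
Reactants: 7 methyl (2E)-3-methyl-5-methylidenetrideca-2,12-dienoate
Product: 9 methyl (2E)-5-hydroperoxy-3,5-dimethyltrideca-2,12-dienoate (racemic), via tertiary bromide 8 (not isolated)
Conditions: HBr (33% in AcOH, 1.05 equiv), CH2Cl2, −30 °C, cold NaHCO3 wash, used crude; then anhydrous H2O2 (about 2 M in Et2O, 10 equiv), AgO2CCF3 (1.2 equiv), Et2O, −20 to 0 °C, dark, blast shield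
Reagents that add atoms: hydrogen peroxide, OO
Why: Ionic Markovnikov hydrobromination touches only the 1,1‑disubstituted alkene (tertiary cation; the vinyl and enoate groups are far less basic), and silver‑assisted SN1 perhydrolysis of the tertiary bromide in excess H2O2 forms the C5–O bond, creating C5 as a racemate.

**Step 5**
Reactants: 9 methyl (2E)-5-hydroperoxy-3,5-dimethyltrideca-2,12-dienoate (racemic)
Product: 10 methyl 2-[(3S,5R)-3,5-dimethyl-5-(oct-7-en-1-yl)-1,2-dioxolan-3-yl]acetate
Conditions: squaramide catalyst built from 9-amino-9-deoxy-epi-quinine or 9-amino-9-deoxy-epi-quinidine and 3,5-bis(trifluoromethyl)aniline (10 mol%, pseudo‑enantiomer giving the (3S) product), toluene (0.05 M), 4 Å MS, −20 °C, 48 h, full conversion; SiO2 chromatography removes the (3S,5S) isomer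
Reagents that add atoms: none
Why: Proposed new method: catalytic enantioselective intramolecular peroxa‑Michael addition. The quinuclidine nitrogen acts as general base on the acidic OOH (pKa about 12–13) while the two squaramide N–H bonds bind the ester carbonyl of the geometrically pure (E)‑enoate. The tight ion pair exposes one face of C3 to a gem‑dialkyl‑accelerated 5‑exo‑trig closure that forms the C3–O bond and the ring. Protonation of the ester enolate by the quinuclidinium ion outruns O–O cleavage to an epoxide and makes the step irreversible at low temperature. Because achiral amines close such hydroperoxides with almost no diastereoselectivity, the remote methyl/alkyl pair at C5 should not override the catalyst. Hence (5R)‑9 gives trans‑(3S,5R)‑10 and (5S)‑9 gives the separable cis‑(3S,5S) isomer (divergent reaction of a racemate, at most 50% yield; the ee of 10 equals the facial selectivity). The closest known reaction types are the amine‑catalysed racemic hydroperoxide oxa‑Michael closure to 1,2‑dioxolane‑3‑acetates and squaramide‑ or thiourea‑catalysed enantioselective oxa‑Michael cyclisations of alcohols.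

**Step 6**
Reactants: 11 (2E,4E)-hepta-2,4-dienal
Product: 12 (1E,3E,5E)-1-iodoocta-1,3,5-triene
Conditions: CrCl2 (6 equiv), CHI3 (2 equiv), THF/dioxane 1:6, 0 °C to rt, dark; used within a day
Reagents that add atoms: iodoform, IC(I)I
Why: Takai olefination; the geminal dichromium reagent adds to the aldehyde and eliminates to the (E)‑iodoalkene, leaving the two existing E alkenes untouched.

**Step 7**
Reactants: 10 methyl 2-[(3S,5R)-3,5-dimethyl-5-(oct-7-en-1-yl)-1,2-dioxolan-3-yl]acetate; 12 (1E,3E,5E)-1-iodoocta-1,3,5-triene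
Product: 14 methyl 2-[(3S,5R)-5-[(9E,11E,13E)-hexadeca-9,11,13-trien-1-yl]-3,5-dimethyl-1,2-dioxolan-3-yl]acetate, via B-alkyl-9-BBN adduct 13 (not isolated)
Conditions: 9-BBN-H (1.3 equiv), THF, 0 °C to rt, 3 h; then 12 (1.2 equiv), Pd(dppf)Cl2 (5 mol%), AsPh3 (5 mol%), Cs2CO3 (2 equiv), DMF/THF/H2O, rt, dark
Reagents that add atoms: none
Why: Chemoselective hydroboration of the terminal alkene followed by room‑temperature B‑alkyl Suzuki–Miyaura coupling forms the sp3–sp2 bond with retention of the iodide geometry; the fully substituted peroxide has no α‑hydrogen and tolerates borane, mild base and the palladium catalyst, so C3 and C5 are untouched.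

**Step 8**
Reactants: 14 methyl 2-[(3S,5R)-5-[(9E,11E,13E)-hexadeca-9,11,13-trien-1-yl]-3,5-dimethyl-1,2-dioxolan-3-yl]acetate
Product: 15 2-[(3S,5R)-5-[(9E,11E,13E)-hexadeca-9,11,13-trien-1-yl]-3,5-dimethyl-1,2-dioxolan-3-yl]acetic acid
Conditions: LiOH (3 equiv), THF/MeOH/H2O, 0 °C to rt; then 1 M HCl to pH 4, 0 °C
Reagents that add atoms: lithium hydroxide, [Li+].[OH-]
Why: Saponification by acyl–oxygen cleavage; aqueous hydroxide does not enolise the ester, so there is no retro‑Michael opening or epimerisation at C3, and the peroxide and triene are inert.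

**Compound list**
1 | 7-bromohept-1-ene | C=CCCCCCBr | starting material
2 | 3-chloro-2-(chloromethyl)prop-1-ene | C=C(CCl)CCl | starting material
3 | hept-6-en-1-ylmagnesium bromide | C=CCCCCC[Mg]Br | intermediate
4 | 2-(chloromethyl)deca-1,9-diene | C=CCCCCCCC(=C)CCl | intermediate
5 | methyl but-2-ynoate | CC#CC(=O)OC | starting material
6 | methyl (2Z)-3-(4,4,5,5-tetramethyl-1,3,2-dioxaborolan-2-yl)but-2-enoate | C/C(B1OC(C)(C)C(C)(C)O1)=C\C(=O)OC | intermediate
7 | methyl (2E)-3-methyl-5-methylidenetrideca-2,12-dienoate | C=CCCCCCCC(=C)C/C(C)=C/C(=O)OC | intermediate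
8 | methyl (2E)-5-bromo-3,5-dimethyltrideca-2,12-dienoate (racemic) | C=CCCCCCCC(C)(Br)C/C(C)=C/C(=O)OC | intermediate
9 | methyl (2E)-5-hydroperoxy-3,5-dimethyltrideca-2,12-dienoate (racemic) | C=CCCCCCCC(C)(OO)C/C(C)=C/C(=O)OC | intermediate
10 | methyl 2-[(3S,5R)-3,5-dimethyl-5-(oct-7-en-1-yl)-1,2-dioxolan-3-yl]acetate | C=CCCCCCC[C@]1(C)C[C@@](C)(CC(=O)OC)OO1 | intermediate
11 | (2E,4E)-hepta-2,4-dienal | CC/C=C/C=C/C=O | starting material
12 | (1E,3E,5E)-1-iodoocta-1,3,5-triene | CC/C=C/C=C/C=C/I | intermediate
13 | methyl 2-[(3S,5R)-5-[8-(9-borabicyclo[3.3.1]nonan-9-yl)octyl]-3,5-dimethyl-1,2-dioxolan-3-yl]acetate | C12CCCC(CCC1)B2CCCCCCCC[C@]1(C)C[C@@](C)(CC(=O)OC)OO1 | intermediate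
14 | methyl 2-[(3S,5R)-5-[(9E,11E,13E)-hexadeca-9,11,13-trien-1-yl]-3,5-dimethyl-1,2-dioxolan-3-yl]acetate | CC/C=C/C=C/C=C/CCCCCCCC[C@]1(C)C[C@@](C)(CC(=O)OC)OO1 | intermediate
15 | 2-[(3S,5R)-5-[(9E,11E,13E)-hexadeca-9,11,13-trien-1-yl]-3,5-dimethyl-1,2-dioxolan-3-yl]acetic acid | CC/C=C/C=C/C=C/CCCCCCCC[C@]1(C)C[C@@](C)(CC(=O)O)OO1 | target

**Totals**
Total step count: 8.
Longest linear sequence: 6 (steps 1, 3, 4, 5, 7, 8).

**Three steps most likely to fail**

Step 5 (the new step). The risks are slow closure on a plain ester, poor facial control, or a racemic background reaction. The fallback uses known chemistry and sets out from 9. The ring is closed with the established achiral protocol (Et2NH 20 mol%, CF3CH2OH, rt), which gives both diastereomers as racemates. Silica gel chromatography isolates the racemic trans ester F2. Preparative HPLC on an amylose tris(3,5-dimethylphenylcarbamate) phase then delivers the (3S,5R) enantiomer, and the route is rejoined at 10.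

Step 4. The risks are loss of a C4 proton from the tertiary cation, giving the conjugated dienoate, and weak capture by H2O2. The fallback sets out from 7 and changes from cationic to radical C–O bond formation. Mukaiyama–Isayama silylperoxidation is used: Co(thd)2 (thd = 2,2,6,6-tetramethylheptane-3,5-dionate, 5 mol%), O2 (1 atm), Et3SiH (1.2 equiv), ClCH2CH2Cl, rt. The reaction is stopped at about 80% conversion to spare the vinyl group and gives the triethylsilyl peroxide F1. Catalytic HCl in MeOH at 0 °C then frees the hydroperoxide, and the route is rejoined at 9.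

Step 7. The risks are decomposition of trienyl iodide 12 and palladium‑induced damage to the peroxide during a slow coupling. The fallback sets out from 10 and builds the triene in two stages. The same borane 13 is coupled (Pd(dppf)Cl2, AsPh3, Cs2CO3, DMF/H2O, rt) with crystalline (2E,4E)-5-bromopenta-2,4-dienal to give the dienal ester F3. A Julia–Kocienski olefination follows with 1-phenyl-5-(propylsulfonyl)-1H-tetrazole (KHMDS, DME, −60 °C, sulfone metalated first). This forms the last E alkene, with a trace of I2 to equilibrate any Z isomer, and the route is rejoined at 14.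

**Further compounds**
F1 | step 4 | methyl (2E)-3,5-dimethyl-5-[(triethylsilyl)peroxy]trideca-2,12-dienoate (racemic) | C=CCCCCCCC(C)(OO[Si](CC)(CC)CC)C/C(C)=C/C(=O)OC
F2 | step 5 | racemic trans ester, methyl 2-[(3S,5R)- and (3R,5S)-3,5-dimethyl-5-(oct-7-en-1-yl)-1,2-dioxolan-3-yl]acetate | C=CCCCCCC[C@]1(C)C[C@@](C)(CC(=O)OC)OO1.C=CCCCCCC[C@@]1(C)C[C@](C)(CC(=O)OC)OO1
F3 | step 7 | methyl 2-[(3S,5R)-3,5-dimethyl-5-[(9E,11E)-13-oxotrideca-9,11-dien-1-yl]-1,2-dioxolan-3-yl]acetate | O=C/C=C/C=C/CCCCCCCC[C@]1(C)C[C@@](C)(CC(=O)OC)OO1
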